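The ten-membered carbocycle is closed last, between the two carbinol carbons C8 and C9 (germacrane numbering), two centres of like (acceptor) polarity. The route exploits that C9 is both a carbinol carbon and the terminus of the 2-(methoxycarbonyl)allyl unit C9–C10(=C1)–C14. In the seco-dialdehyde the C9 aldehyde is part of a 2-formylacrylate, which CrCl2/Et3SiCl should reduce selectively to a γ-siloxyallylchromium. Its addition to the C8 aldehyde closes the ring, sets C8 and C9, regenerates the C1=C10 olefin and delivers O9 silylated and O8 free, so the two different esters can be installed without ambiguity. The trans-lactone stereocentres C6/C7 come from (S)-5-(hydroxymethyl)furan-2(5H)-one.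

Key step: step 16

Remark: germacrane numbering is used throughout (ring C1–C10; lactone C12(=O)–C11(=C13H2) closed on O6; C14 = ester carbon on C10; C15 = hydroxymethyl carbon on C4); the target is read as the 6R,7S,8S,9S isomer with both ring olefins cis in the ring (1(10)E,4E by CIP), and the named starting materials and reagents are assumed to be commercial.

Step 1
Reactants: 1 (S)-5-(hydroxymethyl)furan-2(5H)-one
Product: 2 (S)-5-[(triethylsilyloxy)methyl]furan-2(5H)-one
Conditions: Et3SiCl, imidazole, CH2Cl2, 0 °C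
Reagents that add atoms: chlorotriethylsilane, CC[Si](Cl)(CC)CC
Why: O-silylation of the primary alcohol under mild base should leave the base-sensitive γ-stereocentre (future C6) untouched.

Step 2
Reactants: 2 (S)-5-[(triethylsilyloxy)methyl]furan-2(5H)-one
Product: 3 (4R,5S)-4-(hydroxymethyl)-5-[(triethylsilyloxy)methyl]oxolan-2-one
Conditions: hν (350 nm), benzophenone (cat.), MeOH, 25 °C
Reagents that add atoms: methanol, CO
Why: Benzophenone-sensitised photochemical radical conjugate addition, in which the hydroxymethyl radical should add to the butenolide β-carbon anti to the C5 substituent and so set C7 trans to C6 while bringing in C8.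

Step 3
Reactants: 3 (4R,5S)-4-(hydroxymethyl)-5-[(triethylsilyloxy)methyl]oxolan-2-one
Product: 4 (4R,5S)-4-[(tert-butyldimethylsilyloxy)methyl]-5-[(triethylsilyloxy)methyl]oxolan-2-one
Conditions: t-BuMe2SiCl, imidazole, DMF, 25 °C
Reagents that add atoms: tert-butyl(chloro)dimethylsilane, CC(C)(C)[Si](C)(C)Cl
Why: Silylation of the new primary alcohol gives an O8 protecting group that is more robust than the triethylsilyl ether on O5, so the two can be told apart in step 7.

Step 4
Reactants: 4 (4R,5S)-4-[(tert-butyldimethylsilyloxy)methyl]-5-[(triethylsilyloxy)methyl]oxolan-2-one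
Product: 8 (4R,5S)-4-[(tert-butyldimethylsilyloxy)methyl]-3-methylidene-5-[(triethylsilyloxy)methyl]oxolan-2-one, via lithium enolate 5 (not isolated), via Mannich base 6 (not isolated), via ammonium iodide 7 (not isolated)
Conditions: LiN(i-Pr)2, THF, −78 °C; CH2=NMe2+ I−, −78 → 25 °C; MeI, CH2Cl2, 25 °C; aq. NaHCO3, 25 °C
Reagents that add atoms: N,N-dimethylmethyleneiminium iodide (Eschenmoser's salt), C=[N+](C)C.[I-]
Why: Mannich alkylation of the lactone enolate followed by quaternisation and Hofmann-type (E1cB) elimination is the standard α-methylenation of a γ-butyrolactone and does not touch C6 or C7.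

Step 5
Reactants: 9 4-chloro-1,1-dimethoxybutane
Product: 10 (4,4-dimethoxybutyl)triphenylphosphonium iodide
Conditions: PPh3, NaI, MeCN, 80 °C
Reagents that add atoms: triphenylphosphine, c1ccc(cc1)P(c1ccccc1)c1ccccc1; sodium iodide, [Na+].[I-]
Why: Finkelstein-assisted SN2 quaternisation of the primary halide should give the salt that carries C1 (as acetal) to C4.

Step 6
Reactants: 10 (4,4-dimethoxybutyl)triphenylphosphonium iodide
Product: 12 5,5-dimethoxy-2-(triphenyl-λ5-phosphanylidene)pentanal, via phosphonium ylide 11 (not isolated)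
Conditions: KOtBu (2 equiv), THF, 0 °C; HCO2Et, 0 → 25 °C
Reagents that add atoms: ethyl formate, CCOC=O
Why: C-formylation of the non-stabilised ylide with a formate ester gives the formyl-stabilised ylide, a reagent for (E)-2-alkyl enals.

Step 7
Reactants: 8 (4R,5S)-4-[(tert-butyldimethylsilyloxy)methyl]-3-methylidene-5-[(triethylsilyloxy)methyl]oxolan-2-one; 12 5,5-dimethoxy-2-(triphenyl-λ5-phosphanylidene)pentanal
Product: 14 (E)-3-[(2R,3R)-3-[(tert-butyldimethylsilyloxy)methyl]-4-methylidene-5-oxooxolan-2-yl]-2-(3,3-dimethoxypropyl)prop-2-enal, via lactone aldehyde 13 (not isolated)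
Conditions: (COCl)2, DMSO, CH2Cl2, −78 → −30 °C; i-Pr2NEt, −78 °C; then 12, −78 → 40 °C
Reagents that add atoms: none
Why: Swern activation should cleave and oxidise the primary triethylsilyl ether selectively (the tert-butyldimethylsilyl ether survives) to the α-oxy aldehyde, which is trapped at once in a Wittig reaction with the formyl-stabilised ylide to give the (E)-enal (CHO trans to C6, hence C3 cis to C6), the trans-lactone being the thermodynamic isomer at C6 in any case.

Step 8
Reactants: 14 (E)-3-[(2R,3R)-3-[(tert-butyldimethylsilyloxy)methyl]-4-methylidene-5-oxooxolan-2-yl]-2-(3,3-dimethoxypropyl)prop-2-enal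
Product: 15 (4R,5R)-4-[(tert-butyldimethylsilyloxy)methyl]-5-[(E)-2-(hydroxymethyl)-5,5-dimethoxypent-1-en-1-yl]-3-methylideneoxolan-2-one
Conditions: NaBH4, CeCl3·7H2O, MeOH, −78 °C
Reagents that add atoms: none
Why: Luche 1,2-reduction should convert the enal into the C15 allylic alcohol without conjugate reduction of the α-methylene lactone or attack on the lactone carbonyl.

Step 9
Reactants: 15 (4R,5R)-4-[(tert-butyldimethylsilyloxy)methyl]-5-[(E)-2-(hydroxymethyl)-5,5-dimethoxypent-1-en-1-yl]-3-methylideneoxolan-2-one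
Product: 16 (4R,5R)-4-[(tert-butyldimethylsilyloxy)methyl]-5-[(E)-2-[(tert-butyldiphenylsilyloxy)methyl]-5,5-dimethoxypent-1-en-1-yl]-3-methylideneoxolan-2-one
Conditions: t-BuPh2SiCl, imidazole, CH2Cl2, 25 °C
Reagents that add atoms: tert-butyl(chloro)diphenylsilane, CC(C)(C)[Si](Cl)(c1ccccc1)c1ccccc1
Why: Silylation gives O15 the most robust silyl group of the route, so that it is the last one removed.

Step 10
Reactants: 16 (4R,5R)-4-[(tert-butyldimethylsilyloxy)methyl]-5-[(E)-2-[(tert-butyldiphenylsilyloxy)methyl]-5,5-dimethoxypent-1-en-1-yl]-3-methylideneoxolan-2-one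
Product: 17 (E)-4-[(tert-butyldiphenylsilyloxy)methyl]-5-[(2R,3R)-3-[(tert-butyldimethylsilyloxy)methyl]-4-methylidene-5-oxooxolan-2-yl]pent-4-enal
Conditions: PPTS (cat.), acetone/H2O 9:1, 25 °C
Reagents that add atoms: water, O
Why: Mild acid-catalysed hydrolysis of the acyclic dimethyl acetal should free the C1 aldehyde while both silyl ethers survive.

Step 11
Reactants: 17 (E)-4-[(tert-butyldiphenylsilyloxy)methyl]-5-[(2R,3R)-3-[(tert-butyldimethylsilyloxy)methyl]-4-methylidene-5-oxooxolan-2-yl]pent-4-enal; 18 methyl acrylate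
Product: 19 methyl (E)-6-[(tert-butyldiphenylsilyloxy)methyl]-7-[(2R,3R)-3-[(tert-butyldimethylsilyloxy)methyl]-4-methylidene-5-oxooxolan-2-yl]-3-hydroxy-2-methylidenehept-6-enoate (both C1 epimers)
Conditions: DABCO (1 equiv), neat methyl acrylate, 25 °C
Reagents that add atoms: none
Why: The Morita–Baylis–Hillman reaction of the unhindered aliphatic aldehyde attaches C10, C9 and C14 in one operation; the new carbinol centre is removed in step 12, and the α-substituted acrylate of the lactone cannot turn over under amine catalysis.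

Step 12
Reactants: 19 methyl (E)-6-[(tert-butyldiphenylsilyloxy)methyl]-7-[(2R,3R)-3-[(tert-butyldimethylsilyloxy)methyl]-4-methylidene-5-oxooxolan-2-yl]-3-hydroxy-2-methylidenehept-6-enoate
Product: 20 methyl (2Z,6E)-2-(bromomethyl)-6-[(tert-butyldiphenylsilyloxy)methyl]-7-[(2R,3R)-3-[(tert-butyldimethylsilyloxy)methyl]-4-methylidene-5-oxooxolan-2-yl]hepta-2,6-dienoate
Conditions: NBS, Me2S, CH2Cl2, 0 → 25 °C
Reagents that add atoms: N-bromosuccinimide, O=C1CCC(=O)N1Br
Why: Corey–Kim-type activation of the allylic alcohol and SN2′ bromide transposition should give the thermodynamically preferred 2-(bromomethyl)enoate with CO2Me trans to C2, moving the leaving group onto C9.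

Step 13
Reactants: 20 methyl (2Z,6E)-2-(bromomethyl)-6-[(tert-butyldiphenylsilyloxy)methyl]-7-[(2R,3R)-3-[(tert-butyldimethylsilyloxy)methyl]-4-methylidene-5-oxooxolan-2-yl]hepta-2,6-dienoate
Product: 21 methyl (2Z,6E)-2-(bromomethyl)-6-[(tert-butyldiphenylsilyloxy)methyl]-7-[(2R,3R)-3-(hydroxymethyl)-4-methylidene-5-oxooxolan-2-yl]hepta-2,6-dienoate
Conditions: HF (48% aq.), MeCN, 0 °C
Reagents that add atoms: none
Why: Acidic fluoride desilylation should remove the primary tert-butyldimethylsilyl ether on O8 much faster than the tert-butyldiphenylsilyl ether on O15, and the amine-free medium spares the reactive allylic bromide.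

Step 14
Reactants: 21 methyl (2Z,6E)-2-(bromomethyl)-6-[(tert-butyldiphenylsilyloxy)methyl]-7-[(2R,3R)-3-(hydroxymethyl)-4-methylidene-5-oxooxolan-2-yl]hepta-2,6-dienoate
Product: 22 methyl (2E,6E)-6-[(tert-butyldiphenylsilyloxy)methyl]-2-formyl-7-[(2R,3R)-3-(hydroxymethyl)-4-methylidene-5-oxooxolan-2-yl]hepta-2,6-dienoate
Conditions: N-methylmorpholine N-oxide, 4 Å MS, MeCN, 0 → 25 °C
Reagents that add atoms: N-methylmorpholine N-oxide, C[N+]1([O-])CCOCC1
Why: Amine-oxide (Kornblum/Ganem-type) oxidation of the activated allylic bromide, by O-alkylation at the primary carbon and elimination, should give the C9 aldehyde of the 2-formylacrylate without affecting the saturated C8 alcohol.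

Step 15
Reactants: 22 methyl (2E,6E)-6-[(tert-butyldiphenylsilyloxy)methyl]-2-formyl-7-[(2R,3R)-3-(hydroxymethyl)-4-methylidene-5-oxooxolan-2-yl]hepta-2,6-dienoate
Product: 23 methyl (2E,6E)-6-[(tert-butyldiphenylsilyloxy)methyl]-2-formyl-7-[(2R,3S)-3-formyl-4-methylidene-5-oxooxolan-2-yl]hepta-2,6-dienoate
Conditions: Dess–Martin periodinane, CH2Cl2, 0 °C; filtered through Celite and used at once
Reagents that add atoms: none
Why: Dess–Martin oxidation under base-free conditions should give the C8 aldehyde without epimerisation at C7, migration of the exocyclic olefin or β-elimination of the lactone oxygen, provided the dialdehyde is not stored or chromatographed.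

Step 16
Reactants: 23 methyl (2E,6E)-6-[(tert-butyldiphenylsilyloxy)methyl]-2-formyl-7-[(2R,3S)-3-formyl-4-methylidene-5-oxooxolan-2-yl]hepta-2,6-dienoate
Product: 25 methyl (6R,7R,8S,9S)-15-(tert-butyldiphenylsilyloxy)-8-hydroxy-9-(triethylsilyloxy)-cis,cis-germacra-1(10),4,11(13)-trien-12,6-olid-14-oate, via siloxyallylchromium dichloride 24 (not isolated)
Conditions: CrCl2 (8 equiv), DMF, 25 °C; 23 and Et3SiCl (1.2 equiv) in THF added by syringe pump over 12 h (final 2 mM); pH 7 buffer
Reagents that add atoms: chlorotriethylsilane, CC[Si](Cl)(CC)CC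
Why: Two equivalents of divalent chromium should reduce the silyl-chloride-activated, doubly activated 2-formylacrylate chemoselectively (the aliphatic C8 aldehyde, the esters and the α-methylene lactone are not reduced by CrCl2) to the γ-siloxyallylchromium 24, in which the original C1=C10 geometry is erased; 24 then adds through its oxygen-bearing γ-carbon C9 to the C8 aldehyde in a closed six-membered (Zimmerman–Traxler-type) transition state, which regenerates C1=C10. The closest known reaction type is the CrCl2/trialkylsilyl chloride pinacol-type cross-coupling of α,β-unsaturated aldehydes with aldehydes (a Nozaki–Hiyama-type allylation), applied here intramolecularly under high dilution. The ten-membered carbocycle closes in a 10-exo-trig mode, the allylic transposition placing C1, C10 and C9 all inside the ring. C9 is controlled by the enol-ether geometry of 24 (siloxy group cis to C1 and trans to the ester, axial in the chair), which should give the threo (8,9-trans) pair; C8 is controlled by C7, with attack on the Felkin–Anh face (C9 anti to the C7–C11 bond, passing H7) while the tether holds C9 gauche to C6, which should give 8S and hence 9S; the C1=C10 olefin should re-form with C2 cis to C9, the arrangement that both the ring and A(1,2) strain with the ester favour. The step needs reduction of the enal in preference to the aldehyde (secured by conjugation with the ester), γ- rather than α-attack (secured by the cyclic transition state) and differentiation of the two oxygens (O9 leaves as the triethylsilyl ether and O8 as the free alcohol after hydrolysis of the trivalent chromium alkoxide; adding Et3SiCl together with the substrate keeps it from silylating O8).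

Step 17
Reactants: 25 methyl (6R,7R,8S,9S)-15-(tert-butyldiphenylsilyloxy)-8-hydroxy-9-(triethylsilyloxy)-cis,cis-germacra-1(10),4,11(13)-trien-12,6-olid-14-oate
Product: 26 methyl (6R,7S,8S,9S)-15-(tert-butyldiphenylsilyloxy)-8-(methacryloyloxy)-9-(triethylsilyloxy)-cis,cis-germacra-1(10),4,11(13)-trien-12,6-olid-14-oate
Conditions: methacrylic anhydride, Et3N, DMAP (cat.), CH2Cl2, 0 → 25 °C
Reagents that add atoms: methacrylic anhydride, C=C(C)C(=O)OC(=O)C(C)=C
Why: DMAP-catalysed acylation of the only free hydroxyl (O8) should install the methacrylate with retention at C8.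

Step 18
Reactants: 26 methyl (6R,7S,8S,9S)-15-(tert-butyldiphenylsilyloxy)-8-(methacryloyloxy)-9-(triethylsilyloxy)-cis,cis-germacra-1(10),4,11(13)-trien-12,6-olid-14-oate
Product: 27 methyl (6R,7S,8S,9S)-15-(tert-butyldiphenylsilyloxy)-9-hydroxy-8-(methacryloyloxy)-cis,cis-germacra-1(10),4,11(13)-trien-12,6-olid-14-oate
Conditions: HF·pyridine, pyridine, THF, 0 °C
Reagents that add atoms: none
Why: Buffered fluoride desilylation should cleave the triethylsilyl ether far faster than the tert-butyldiphenylsilyl ether, and the weakly acidic medium disfavours 8→9 acyl migration.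

Step 19
Reactants: 27 methyl (6R,7S,8S,9S)-15-(tert-butyldiphenylsilyloxy)-9-hydroxy-8-(methacryloyloxy)-cis,cis-germacra-1(10),4,11(13)-trien-12,6-olid-14-oate
Product: 28 methyl (6R,7S,8S,9S)-9-acetoxy-15-(tert-butyldiphenylsilyloxy)-8-(methacryloyloxy)-cis,cis-germacra-1(10),4,11(13)-trien-12,6-olid-14-oate
Conditions: Ac2O, pyridine, DMAP (cat.), CH2Cl2, 0 °C
Reagents that add atoms: acetic anhydride, CC(=O)OC(C)=O
Why: Acetylation of the freed allylic O9 hydroxyl should proceed with retention at C9 and be carried out immediately, so that acyl migration has no time to compete.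

Step 20
Reactants: 28 methyl (6R,7S,8S,9S)-9-acetoxy-15-(tert-butyldiphenylsilyloxy)-8-(methacryloyloxy)-cis,cis-germacra-1(10),4,11(13)-trien-12,6-olid-14-oate
Product: 29 methyl (6R,7S,8S,9S)-9-acetoxy-15-hydroxy-8-(methacryloyloxy)-cis,cis-germacra-1(10),4,11(13)-trien-12,6-olid-14-oate (CNP0179134.2)
Conditions: HF·pyridine, THF, 25 °C
Reagents that add atoms: none
Why: Acidic fluoride cleavage of the primary allylic silyl ether should free the C15 alcohol without hydrolysis or migration of the acetate, the methacrylate or the lactone.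

Compound list

1 | (S)-5-(hydroxymethyl)furan-2(5H)-one | OC[C@H]1OC(=O)C=C1 | starting material
2 | (S)-5-[(triethylsilyloxy)methyl]furan-2(5H)-one | CC[Si](CC)(CC)OC[C@H]1OC(=O)C=C1 | intermediate
3 | (4R,5S)-4-(hydroxymethyl)-5-[(triethylsilyloxy)methyl]oxolan-2-one (4,5-trans) | OC[C@H]1CC(=O)O[C@@H]1CO[Si](CC)(CC)CC | intermediate
4 | (4R,5S)-4-[(tert-butyldimethylsilyloxy)methyl]-5-[(triethylsilyloxy)methyl]oxolan-2-one | CC(C)(C)[Si](C)(C)OC[C@H]1CC(=O)O[C@@H]1CO[Si](CC)(CC)CC | intermediate
5 | lithium enolate of 4 | CC(C)(C)[Si](C)(C)OC[C@H]1C=C(O[Li])O[C@@H]1CO[Si](CC)(CC)CC | intermediate (not isolated)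
6 | Mannich base, 3-[(dimethylamino)methyl] derivative of 4 (C3 epimers) | CC(C)(C)[Si](C)(C)OC[C@H]1C(CN(C)C)C(=O)O[C@@H]1CO[Si](CC)(CC)CC | intermediate (not isolated)
7 | 3-[(trimethylammonio)methyl] derivative of 4, iodide | CC(C)(C)[Si](C)(C)OC[C@H]1C(C[N+](C)(C)C)C(=O)O[C@@H]1CO[Si](CC)(CC)CC.[I-] | intermediate (not isolated)
8 | (4R,5S)-4-[(tert-butyldimethylsilyloxy)methyl]-3-methylidene-5-[(triethylsilyloxy)methyl]oxolan-2-one | CC(C)(C)[Si](C)(C)OC[C@H]1C(=C)C(=O)O[C@@H]1CO[Si](CC)(CC)CC | intermediate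
9 | 4-chloro-1,1-dimethoxybutane | COC(CCCCl)OC | starting material
10 | (4,4-dimethoxybutyl)triphenylphosphonium iodide | COC(CCC[P+](c1ccccc1)(c1ccccc1)c1ccccc1)OC.[I-] | intermediate
11 | (4,4-dimethoxybutylidene)triphenylphosphorane | COC(CCC=P(c1ccccc1)(c1ccccc1)c1ccccc1)OC | intermediate (not isolated)
12 | 5,5-dimethoxy-2-(triphenyl-λ5-phosphanylidene)pentanal | COC(CCC(C=O)=P(c1ccccc1)(c1ccccc1)c1ccccc1)OC | intermediate
13 | (2S,3R)-3-[(tert-butyldimethylsilyloxy)methyl]-4-methylidene-5-oxooxolane-2-carbaldehyde | CC(C)(C)[Si](C)(C)OC[C@H]1C(=C)C(=O)O[C@@H]1C=O | intermediate (not isolated)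
14 | (E)-3-[(2R,3R)-3-[(tert-butyldimethylsilyloxy)methyl]-4-methylidene-5-oxooxolan-2-yl]-2-(3,3-dimethoxypropyl)prop-2-enal | CC(C)(C)[Si](C)(C)OC[C@H]1C(=C)C(=O)O[C@@H]1/C=C(/C=O)CCC(OC)OC | intermediate
15 | (4R,5R)-4-[(tert-butyldimethylsilyloxy)methyl]-5-[(E)-2-(hydroxymethyl)-5,5-dimethoxypent-1-en-1-yl]-3-methylideneoxolan-2-one | CC(C)(C)[Si](C)(C)OC[C@H]1C(=C)C(=O)O[C@@H]1/C=C(/CO)CCC(OC)OC | intermediate
16 | (4R,5R)-4-[(tert-butyldimethylsilyloxy)methyl]-5-[(E)-2-[(tert-butyldiphenylsilyloxy)methyl]-5,5-dimethoxypent-1-en-1-yl]-3-methylideneoxolan-2-one | CC(C)(C)[Si](C)(C)OC[C@H]1C(=C)C(=O)O[C@@H]1/C=C(/CO[Si](c2ccccc2)(c2ccccc2)C(C)(C)C)CCC(OC)OC | intermediate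
17 | (E)-4-[(tert-butyldiphenylsilyloxy)methyl]-5-[(2R,3R)-3-[(tert-butyldimethylsilyloxy)methyl]-4-methylidene-5-oxooxolan-2-yl]pent-4-enal | CC(C)(C)[Si](C)(C)OC[C@H]1C(=C)C(=O)O[C@@H]1/C=C(/CO[Si](c2ccccc2)(c2ccccc2)C(C)(C)C)CCC=O | intermediate
18 | methyl acrylate | C=CC(=O)OC | starting material
19 | methyl (E)-6-[(tert-butyldiphenylsilyloxy)methyl]-7-[(2R,3R)-3-[(tert-butyldimethylsilyloxy)methyl]-4-methylidene-5-oxooxolan-2-yl]-3-hydroxy-2-methylidenehept-6-enoate (both C1 epimers) | CC(C)(C)[Si](C)(C)OC[C@H]1C(=C)C(=O)O[C@@H]1/C=C(/CO[Si](c2ccccc2)(c2ccccc2)C(C)(C)C)CCC(O)C(=C)C(=O)OC | intermediate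
20 | methyl (2Z,6E)-2-(bromomethyl)-6-[(tert-butyldiphenylsilyloxy)methyl]-7-[(2R,3R)-3-[(tert-butyldimethylsilyloxy)methyl]-4-methylidene-5-oxooxolan-2-yl]hepta-2,6-dienoate | CC(C)(C)[Si](C)(C)OC[C@H]1C(=C)C(=O)O[C@@H]1/C=C(/CO[Si](c2ccccc2)(c2ccccc2)C(C)(C)C)CC/C=C(/C(=O)OC)CBr | intermediate
21 | methyl (2Z,6E)-2-(bromomethyl)-6-[(tert-butyldiphenylsilyloxy)methyl]-7-[(2R,3R)-3-(hydroxymethyl)-4-methylidene-5-oxooxolan-2-yl]hepta-2,6-dienoate | OC[C@H]1C(=C)C(=O)O[C@@H]1/C=C(/CO[Si](c2ccccc2)(c2ccccc2)C(C)(C)C)CC/C=C(/C(=O)OC)CBr | intermediate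
22 | methyl (2E,6E)-6-[(tert-butyldiphenylsilyloxy)methyl]-2-formyl-7-[(2R,3R)-3-(hydroxymethyl)-4-methylidene-5-oxooxolan-2-yl]hepta-2,6-dienoate | OC[C@H]1C(=C)C(=O)O[C@@H]1/C=C(/CO[Si](c2ccccc2)(c2ccccc2)C(C)(C)C)CC/C=C(/C(=O)OC)C=O | intermediate
23 | methyl (2E,6E)-6-[(tert-butyldiphenylsilyloxy)methyl]-2-formyl-7-[(2R,3S)-3-formyl-4-methylidene-5-oxooxolan-2-yl]hepta-2,6-dienoate (seco-dialdehyde) | O=C[C@H]1C(=C)C(=O)O[C@@H]1/C=C(/CO[Si](c2ccccc2)(c2ccccc2)C(C)(C)C)CC/C=C(/C(=O)OC)C=O | intermediate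
24 | γ-(triethylsiloxy)allylchromium dichloride from 23 (trivalent chromium on C1, siloxy group cis to C1, C1 configuration undefined) | O=C[C@H]1C(=C)C(=O)O[C@@H]1/C=C(/CO[Si](c2ccccc2)(c2ccccc2)C(C)(C)C)CCC([Cr](Cl)Cl)/C(C(=O)OC)=C\O[Si](CC)(CC)CC | intermediate (not isolated)
25 | methyl (6R,7R,8S,9S)-15-(tert-butyldiphenylsilyloxy)-8-hydroxy-9-(triethylsilyloxy)-cis,cis-germacra-1(10),4,11(13)-trien-12,6-olid-14-oate | O[C@H]1[C@H]2C(=C)C(=O)O[C@@H]2/C=C(/CO[Si](c3ccccc3)(c3ccccc3)C(C)(C)C)CC/C=C(/C(=O)OC)[C@@H]1O[Si](CC)(CC)CC | intermediate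
26 | methyl (6R,7S,8S,9S)-15-(tert-butyldiphenylsilyloxy)-8-(methacryloyloxy)-9-(triethylsilyloxy)-cis,cis-germacra-1(10),4,11(13)-trien-12,6-olid-14-oate | C=C(C)C(=O)O[C@H]1[C@H]2C(=C)C(=O)O[C@@H]2/C=C(/CO[Si](c3ccccc3)(c3ccccc3)C(C)(C)C)CC/C=C(/C(=O)OC)[C@@H]1O[Si](CC)(CC)CC | intermediate
27 | methyl (6R,7S,8S,9S)-15-(tert-butyldiphenylsilyloxy)-9-hydroxy-8-(methacryloyloxy)-cis,cis-germacra-1(10),4,11(13)-trien-12,6-olid-14-oate | C=C(C)C(=O)O[C@H]1[C@H]2C(=C)C(=O)O[C@@H]2/C=C(/CO[Si](c3ccccc3)(c3ccccc3)C(C)(C)C)CC/C=C(/C(=O)OC)[C@@H]1O | intermediate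
28 | methyl (6R,7S,8S,9S)-9-acetoxy-15-(tert-butyldiphenylsilyloxy)-8-(methacryloyloxy)-cis,cis-germacra-1(10),4,11(13)-trien-12,6-olid-14-oate | C=C(C)C(=O)O[C@H]1[C@H]2C(=C)C(=O)O[C@@H]2/C=C(/CO[Si](c3ccccc3)(c3ccccc3)C(C)(C)C)CC/C=C(/C(=O)OC)[C@@H]1OC(C)=O | intermediate
29 | methyl (6R,7S,8S,9S)-9-acetoxy-15-hydroxy-8-(methacryloyloxy)-cis,cis-germacra-1(10),4,11(13)-trien-12,6-olid-14-oate (CNP0179134.2) | C=C(C)C(=O)O[C@H]1[C@H]2C(=C)C(=O)O[C@@H]2/C=C(/CO)CC/C=C(/C(=O)OC)[C@@H]1OC(C)=O | target

Total step count: 20. Longest linear sequence: 18 (steps 1–4 and 7–20; steps 5 and 6 make the ylide 12).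

Steps most likely to fail

1. Step 16. The allylchromium may be protonated or couple between molecules before it reaches across the forming ten-membered ring. Facial selectivity at C8 or the threo preference may also be poor, and silyl transfer may blur the O8/O9 differentiation. The fallback sets out from 23 and replaces the allylmetal addition by a ketyl coupling: a titanium-induced (McMurry-type) pinacol macrocyclisation (TiCl3(DME)1.5, zinc–copper couple, DME, 25 °C, slow addition). This would join the same two carbonyl carbons with retention of the enal geometry and, as is usual for medium rings, should favour the trans (threo) diol, methyl (6R,7R,8S,9S)-15-(tert-butyldiphenylsilyloxy)-8,9-dihydroxy-cis,cis-germacra-1(10),4,11(13)-trien-12,6-olid-14-oate F1. The two hydroxyls are then told apart by reactivity instead of by the silyl group. The 9-hydroxyl is flanked by the fully substituted C10 and hydrogen-bonded to the C14 ester, so methacrylic anhydride (1.05 equiv, DMAP, −40 °C) should acylate O8 first, and the fallback comes back to the route at 27.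

2. Step 15. Once the C8 aldehyde exists, its α-hydrogen (H7) is also allylic to the exocyclic C11=C13 olefin. Enolisation could therefore move that olefin into conjugation or expel the lactone oxygen by β-elimination during oxidation, work-up or the slow addition of step 16. The fallback sets out from 17 and masks the exocyclic methylene before any of this chemistry. Conjugate addition of thiophenol (PhSH, cat. Et3N, CH2Cl2) to the only Michael acceptor present gives the sulfide aldehyde F2. This is carried through the same operations as steps 11–16: Morita–Baylis–Hillman adduct F3; allylic bromide F4 (PBr3, Et2O, 0 °C, in place of NBS/Me2S, which could attack the sulfide); bromo alcohol F5; hydroxy formylacrylate F6; dialdehyde F7; and macrocyclic sulfide F8 after the CrCl2/Et3SiCl ring closure. Oxidation with mCPBA at −78 °C then gives the sulfoxide F9, whose thermal syn-elimination (toluene, 90 °C), which can only take the C11 hydrogen, unveils the α-methylene lactone, and the fallback comes back to the route at 25.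

3. Step 11. The amine-catalysed coupling of an aliphatic aldehyde with methyl acrylate is slow, and over several days DABCO may add reversibly to the α-methylene lactone or promote aldol self-condensation of 17. The fallback sets out from 17 and makes the same carbon–carbon bond with an organometallic instead of a nucleophilic catalyst: Nozaki–Hiyama–Kishi coupling with methyl 2-bromoacrylate (CrCl2, NiCl2 (cat.), DMF, 25 °C) adds the α-(methoxycarbonyl)vinylchromium reagent to the aldehyde. Neither the silyl ethers nor the lactone should be affected, and the coupling gives the adduct 19 directly, where the fallback comes back to the route.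

Further compounds
F1 | step 16 | methyl (6R,7R,8S,9S)-15-(tert-butyldiphenylsilyloxy)-8,9-dihydroxy-cis,cis-germacra-1(10),4,11(13)-trien-12,6-olid-14-oate | O[C@H]1[C@H]2C(=C)C(=O)O[C@@H]2/C=C(/CO[Si](c3ccccc3)(c3ccccc3)C(C)(C)C)CC/C=C(/C(=O)OC)[C@@H]1O
F2 | step 15 | thiophenol adduct of 17 (3-[(phenylsulfanyl)methyl] lactone, C11 epimers) | CC(C)(C)[Si](C)(C)OC[C@H]1C(CSc2ccccc2)C(=O)O[C@@H]1/C=C(/CO[Si](c2ccccc2)(c2ccccc2)C(C)(C)C)CCC=O
F3 | step 15 | Morita–Baylis–Hillman adduct of F2 with methyl acrylate | CC(C)(C)[Si](C)(C)OC[C@H]1C(CSc2ccccc2)C(=O)O[C@@H]1/C=C(/CO[Si](c2ccccc2)(c2ccccc2)C(C)(C)C)CCC(O)C(=C)C(=O)OC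
F4 | step 15 | (Z)-2-(bromomethyl)enoate from F3 (sulfide analogue of 20) | CC(C)(C)[Si](C)(C)OC[C@H]1C(CSc2ccccc2)C(=O)O[C@@H]1/C=C(/CO[Si](c2ccccc2)(c2ccccc2)C(C)(C)C)CC/C=C(/C(=O)OC)CBr
F5 | step 15 | bromo alcohol (sulfide analogue of 21) | OC[C@H]1C(CSc2ccccc2)C(=O)O[C@@H]1/C=C(/CO[Si](c2ccccc2)(c2ccccc2)C(C)(C)C)CC/C=C(/C(=O)OC)CBr
F6 | step 15 | hydroxy formylacrylate (sulfide analogue of 22) | OC[C@H]1C(CSc2ccccc2)C(=O)O[C@@H]1/C=C(/CO[Si](c2ccccc2)(c2ccccc2)C(C)(C)C)CC/C=C(/C(=O)OC)C=O
F7 | step 15 | dialdehyde (sulfide analogue of 23) | O=C[C@H]1C(CSc2ccccc2)C(=O)O[C@@H]1/C=C(/CO[Si](c2ccccc2)(c2ccccc2)C(C)(C)C)CC/C=C(/C(=O)OC)C=O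
F8 | step 15 | macrocyclic sulfide (13-phenylsulfanyl-11,13-dihydro analogue of 25) | O[C@H]1[C@H]2C(CSc3ccccc3)C(=O)O[C@@H]2/C=C(/CO[Si](c3ccccc3)(c3ccccc3)C(C)(C)C)CC/C=C(/C(=O)OC)[C@@H]1O[Si](CC)(CC)CC
F9 | step 15 | macrocyclic sulfoxide from F8 | O[C@H]1[C@H]2C(CS(=O)c3ccccc3)C(=O)O[C@@H]2/C=C(/CO[Si](c3ccccc3)(c3ccccc3)C(C)(C)C)CC/C=C(/C(=O)OC)[C@@H]1O[Si](CC)(CC)CC
F0 | step 11 | none | none
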